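**Retrosynthetic overview**
1. Target 24 ⇒ diol 15 + bromodienamide 23: the triene is closed last by a Heck coupling at the C4 vinyl group.
2. 15 ⇒ α-iodoenone boronate 13 + primary amide 7 (copper-catalysed C2–N coupling); 13 ⇒ enone boronate 12 by α-iodination.
3. 12 (C4 and C5 set together) ⇒ achiral p-quinol 10 by an organocatalytic, boron-tethered desymmetrising oxa-Michael addition; 10 ⇒ quinone monoketal 8 + vinylmagnesium bromide.
4. 7 ⇒ (R)-2-methylhexanal 2 (asymmetric hydroformylation of hex-1-ene 1) + two stabilised Wittig ylides; 23 ⇒ glutaconaldehyde salt 19 + cyclopentane-1,3-dione 16.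
5. Rings: both carbocycles are bought (8, 16); the only ring closed on the way is the temporary dioxaborolane (step 6), opened again in step 8.

Assumption: the sense of induction of the chiral catalyst in step 1 is as written; should it be reversed, the mirror-image ligand is used with no other change. In step 6 the sense is to be established on the first run.

Ring atoms are numbered as in a cyclohex-2-en-1-one: C1 = ketone, C2 = N-bearing carbon, C4 = carbinol carbon with the triene, C5 = CHOH. The target is (4S,5R) with the two hydroxyls cis, and (6R) in the acyl chain.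

**Route**

Step 1
Reactants: 1 hex-1-ene
Product: 2 (2R)-2-methylhexanal
Conditions: Rh(acac)(CO)2 (0.4 mol%), (Rax,R,R)-BOBPHOS (0.5 mol%), CO/H2 1:1 (5 bar), toluene, 20 °C; branched/linear ca. 3:1, 2 separated from heptanal by spinning-band distillation
Reagents that add atoms: carbon monoxide, [C-]#[O+]
Why: Branched-selective asymmetric hydroformylation of an alkyl alkene, in which the phospholane–phosphite ligand fixes the alkene face during hydride insertion and sets the (R) centre (about 93% ee reported for this substrate).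

Step 2
Reactants: 2 (2R)-2-methylhexanal; 3 2-(triphenylphosphoranylidene)propanal
Product: 4 (2E,4R)-2,4-dimethyloct-2-enal
Conditions: toluene, 90 °C, 16 h
Reagents that add atoms: none
Why: Wittig olefination with a stabilised formyl ylide is E-selective and non-basic, so the α-centre of 2 is carried over without epimerisation and becomes a non-enolisable allylic centre.

Step 3
Reactants: 4 (2E,4R)-2,4-dimethyloct-2-enal; 5 ethyl 2-(triphenylphosphoranylidene)propanoate
Product: 6 ethyl (2E,4E,6R)-2,4,6-trimethyldeca-2,4-dienoate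
Conditions: CH2Cl2, 40 °C, 24 h
Reagents that add atoms: none
Why: A second stabilised-ylide Wittig olefination gives the (2E) trisubstituted enoate and leaves the existing alkene and stereocentre untouched.

Step 4
Reactants: 6 ethyl (2E,4E,6R)-2,4,6-trimethyldeca-2,4-dienoate
Product: 7 (2E,4E,6R)-2,4,6-trimethyldeca-2,4-dienamide
Conditions: Me3Al, NH4Cl, toluene, 0 → 50 °C; then dilute aq. HCl
Reagents that add atoms: ammonium chloride, [NH4+].[Cl-]
Why: Weinreb aminolysis, in which the aluminium amide made in the flask converts the hindered conjugated ester directly into the primary amide without touching the diene.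

Step 5
Reactants: 8 4,4-dimethoxycyclohexa-2,5-dien-1-one
Product: 10 4-hydroxy-4-vinylcyclohexa-2,5-dien-1-one, via ketal carbinol 9 (not isolated)
Conditions: CH2=CHMgBr, THF, −78 °C; then 10% aq. AcOH, 0 → 23 °C
Reagents that add atoms: vinylmagnesium bromide, C=C[Mg]Br; water, O
Why: Grignard 1,2-addition to the quinone monoketal carbonyl followed by mild ketal hydrolysis gives the achiral, symmetric p-quinol.

Step 6
Reactants: 10 4-hydroxy-4-vinylcyclohexa-2,5-dien-1-one
Product: 12 (3aR,7aS)-2-phenyl-7a-vinyl-3a,7a-dihydro-1,3,2-benzodioxaborol-5(4H)-one, via boronic hemiester 11 (not isolated)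
Conditions: PhB(OH)2 (1.2 equiv), quinidine- or quinine-derived 9-epi-amino thiourea bearing 3,5-bis(trifluoromethyl)phenyl (10 mol%, whichever pseudo-enantiomer leads to the 3aR,7aS boronate), 4 Å MS, toluene, 23 °C
Reagents that add atoms: phenylboronic acid, OB(O)c1ccccc1
Why: Proposed new method: the tertiary quinol OH condenses with PhB(OH)2 to hemiester 11, the quinuclidine nitrogen of the catalyst binds boron and makes the remaining B–OH oxygen nucleophilic while the thiourea hydrogen-bonds the dienone carbonyl, so this oxygen adds in a 5-exo oxa-Michael fashion to only one of the two enantiotopic β-carbons, which sets C4 (S) and C5 (R) at once with the five-membered boronate tether forcing the cis-diol; the closest known reaction types are the amine–thiourea-catalysed boronic acid hemiester oxa-Michael addition to acyclic γ-hydroxy enones and the Brønsted acid-catalysed acetalisation/oxa-Michael desymmetrisation of p-quinols, but a boron-tethered desymmetrisation of a quinol has not been described.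

Step 7
Reactants: 12 (3aR,7aS)-2-phenyl-7a-vinyl-3a,7a-dihydro-1,3,2-benzodioxaborol-5(4H)-one
Product: 13 (3aR,7aS)-6-iodo-2-phenyl-7a-vinyl-3a,7a-dihydro-1,3,2-benzodioxaborol-5(4H)-one
Conditions: I2 (1.5 equiv), pyridine/CH2Cl2 1:1, 0 → 23 °C; brief cold aq. Na2S2O3 wash
Reagents that add atoms: iodine, II
Why: Johnson α-iodination (pyridine conjugate addition, iodination of the enolate, elimination) functionalises only the vinylic α-carbon and leaves the vinyl group, the boronate and both stereocentres alone.

Step 8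
Reactants: 13 (3aR,7aS)-6-iodo-2-phenyl-7a-vinyl-3a,7a-dihydro-1,3,2-benzodioxaborol-5(4H)-one; 7 (2E,4E,6R)-2,4,6-trimethyldeca-2,4-dienamide
Product: 15 (2E,4E,6R)-N-[(3S,4R)-3-ethenyl-3,4-dihydroxy-6-oxocyclohex-1-en-1-yl]-2,4,6-trimethyldeca-2,4-dienamide, via amido boronate 14 (not isolated)
Conditions: CuI (10 mol%), N,N'-dimethylethylenediamine (20 mol%), K3PO4, toluene, 60 °C, N2; then pinacol, EtOAc/H2O, 23 °C
Reagents that add atoms: none
Why: Goldberg-type copper-catalysed amidation of the activated vinyl iodide forms the C2–N bond while the boronate shields the base-sensitive β-oxy ketone (no oxidant is present to transfer phenyl to copper), and pinacol then frees the cis-diol by transesterification without touching either stereocentre.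

Step 9
Reactants: 16 cyclopentane-1,3-dione
Product: 17 2-(hydroxyimino)cyclopentane-1,3-dione
Conditions: NaNO2, aq. HCl, 0 °C
Reagents that add atoms: sodium nitrite, [Na+].[O-]N=O
Why: Nitrosation of the doubly activated methylene, the nitroso compound tautomerising to the oxime.

Step 10
Reactants: 17 2-(hydroxyimino)cyclopentane-1,3-dione
Product: 18 2-amino-3-hydroxycyclopent-2-en-1-one hydrochloride
Conditions: H2 (3 bar), 10% Pd/C, HCl (1.1 equiv), EtOH, 23 °C
Reagents that add atoms: hydrogen chloride, Cl
Why: Catalytic hydrogenation of the oxime to the amine, trapped as its hydrochloride so that the α-amino ketone cannot self-condense.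

Step 11
Reactants: 19 potassium (1E,3E)-5-oxopenta-1,3-dien-1-olate (glutaconaldehyde potassium salt)
Product: 20 (2E,4E)-5-bromopenta-2,4-dienal
Conditions: PPh3, Br2, CH2Cl2, 0 → 23 °C; cat. I2 to equilibrate to the E,E isomer
Reagents that add atoms: bromine, BrBr
Why: The enolate oxygen is activated as an oxyphosphonium ion and replaced by bromide in a vinylogous addition–elimination driven by formation of the phosphine oxide.

Step 12
Reactants: 20 (2E,4E)-5-bromopenta-2,4-dienal
Product: 21 (2E,4E)-5-bromopenta-2,4-dienoic acid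
Conditions: NaClO2, NaH2PO4, 2-methylbut-2-ene, t-BuOH/H2O, 0 → 23 °C
Reagents that add atoms: sodium chlorite, [Na+].[O-]Cl=O
Why: Pinnick oxidation converts the enal into the acid without isomerising or halogenating the bromodiene.

Step 13
Reactants: 21 (2E,4E)-5-bromopenta-2,4-dienoic acid; 18 2-amino-3-hydroxycyclopent-2-en-1-one hydrochloride
Product: 23 (2E,4E)-5-bromo-N-(2-hydroxy-5-oxocyclopent-1-en-1-yl)penta-2,4-dienamide, via acid chloride 22 (not isolated)
Conditions: (COCl)2, cat. DMF, CH2Cl2, 0 °C; then 18, Et3N, THF, 0 → 23 °C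
Reagents that add atoms: none
Why: N-acylation through the acid chloride, any O-acyl enol ester formed first passing its acyl group on to nitrogen to give the more stable amide.

Step 14
Reactants: 15 (2E,4E,6R)-N-[(3S,4R)-3-ethenyl-3,4-dihydroxy-6-oxocyclohex-1-en-1-yl]-2,4,6-trimethyldeca-2,4-dienamide; 23 (2E,4E)-5-bromo-N-(2-hydroxy-5-oxocyclopent-1-en-1-yl)penta-2,4-dienamide
Product: 24 (2E,4E,6R)-N-[(3S,4R)-3,4-dihydroxy-3-{(1E,3E,5E)-7-[(2-hydroxy-5-oxocyclopent-1-en-1-yl)amino]-7-oxohepta-1,3,5-trien-1-yl}-6-oxocyclohex-1-en-1-yl]-2,4,6-trimethyldeca-2,4-dienamide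
Conditions: Pd(OAc)2 (10 mol%), Bu4NCl, NaHCO3, DMF, 50 °C, N2, dark
Reagents that add atoms: none
Why: Heck reaction under Jeffery conditions, in which oxidative addition keeps the bromodiene geometry, insertion occurs at the terminal vinyl carbon, and syn β-hydride elimination (possible only away from the quaternary carbinol carbon) gives the new E-alkene without touching C4 or C5.

**Compound list**
1 | hex-1-ene | C=CCCCC | starting material
2 | (2R)-2-methylhexanal | CCCC[C@@H](C)C=O | intermediate
3 | 2-(triphenylphosphoranylidene)propanal | O=CC(C)=P(c1ccccc1)(c1ccccc1)c1ccccc1 | starting material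
4 | (2E,4R)-2,4-dimethyloct-2-enal | CCCC[C@@H](C)/C=C(\C)C=O | intermediate
5 | ethyl 2-(triphenylphosphoranylidene)propanoate | CCOC(=O)C(C)=P(c1ccccc1)(c1ccccc1)c1ccccc1 | starting material
6 | ethyl (2E,4E,6R)-2,4,6-trimethyldeca-2,4-dienoate | CCCC[C@@H](C)/C=C(C)/C=C(\C)C(=O)OCC | intermediate
7 | (2E,4E,6R)-2,4,6-trimethyldeca-2,4-dienamide | CCCC[C@@H](C)/C=C(C)/C=C(\C)C(N)=O | intermediate
8 | 4,4-dimethoxycyclohexa-2,5-dien-1-one | COC1(OC)C=CC(=O)C=C1 | starting material
9 | 4,4-dimethoxy-1-vinylcyclohexa-2,5-dien-1-ol (ketal carbinol, as its magnesium alkoxide until the quench) | C=CC1(O)C=CC(OC)(OC)C=C1 | intermediate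
10 | 4-hydroxy-4-vinylcyclohexa-2,5-dien-1-one | C=CC1(O)C=CC(=O)C=C1 | intermediate
11 | 4-{[hydroxy(phenyl)boranyl]oxy}-4-vinylcyclohexa-2,5-dien-1-one (boronic hemiester) | C=CC1(OB(O)c2ccccc2)C=CC(=O)C=C1 | intermediate
12 | (3aR,7aS)-2-phenyl-7a-vinyl-3a,7a-dihydro-1,3,2-benzodioxaborol-5(4H)-one (cyclic phenylboronate of (4S,5R)-4,5-dihydroxy-4-vinylcyclohex-2-en-1-one) | C1=C[C@]2(C=C)OB(c3ccccc3)O[C@@H]2CC1=O | intermediate
13 | (3aR,7aS)-6-iodo-2-phenyl-7a-vinyl-3a,7a-dihydro-1,3,2-benzodioxaborol-5(4H)-one | IC1=C[C@]2(C=C)OB(c3ccccc3)O[C@@H]2CC1=O | intermediate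
14 | (2E,4E,6R)-2,4,6-trimethyl-N-[(3aR,7aS)-5-oxo-2-phenyl-7a-vinyl-3a,4,5,7a-tetrahydro-1,3,2-benzodioxaborol-6-yl]deca-2,4-dienamide (amido boronate) | CCCC[C@@H](C)/C=C(C)/C=C(\C)C(=O)NC1=C[C@]2(C=C)OB(c3ccccc3)O[C@@H]2CC1=O | intermediate
15 | (2E,4E,6R)-N-[(3S,4R)-3-ethenyl-3,4-dihydroxy-6-oxocyclohex-1-en-1-yl]-2,4,6-trimethyldeca-2,4-dienamide | CCCC[C@@H](C)/C=C(C)/C=C(\C)C(=O)NC1=C[C@@](O)(C=C)[C@H](O)CC1=O | intermediate
16 | cyclopentane-1,3-dione | O=C1CCC(=O)C1 | starting material
17 | 2-(hydroxyimino)cyclopentane-1,3-dione | O=C1CCC(=O)C1=NO | intermediate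
18 | 2-amino-3-hydroxycyclopent-2-en-1-one hydrochloride | Cl.NC1=C(O)CCC1=O | intermediate
19 | potassium (1E,3E)-5-oxopenta-1,3-dien-1-olate | [K+].[O-]/C=C/C=C/C=O | starting material
20 | (2E,4E)-5-bromopenta-2,4-dienal | O=C/C=C/C=C/Br | intermediate
21 | (2E,4E)-5-bromopenta-2,4-dienoic acid | OC(=O)/C=C/C=C/Br | intermediate
22 | (2E,4E)-5-bromopenta-2,4-dienoyl chloride | ClC(=O)/C=C/C=C/Br | intermediate
23 | (2E,4E)-5-bromo-N-(2-hydroxy-5-oxocyclopent-1-en-1-yl)penta-2,4-dienamide | Br/C=C/C=C/C(=O)NC1=C(O)CCC1=O | intermediate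
24 | (2E,4E,6R)-N-[(3S,4R)-3,4-dihydroxy-3-{(1E,3E,5E)-7-[(2-hydroxy-5-oxocyclopent-1-en-1-yl)amino]-7-oxohepta-1,3,5-trien-1-yl}-6-oxocyclohex-1-en-1-yl]-2,4,6-trimethyldeca-2,4-dienamide | CCCC[C@@H](C)/C=C(C)/C=C(\C)C(=O)NC1=C[C@@](O)(/C=C/C=C/C=C/C(=O)NC2=C(O)CCC2=O)[C@H](O)CC1=O | target

**Step count and risks**
Total step count: 14. Longest linear sequence: 6 steps (steps 1, 2, 3, 4, 8, 14; hex-1-ene to 24).

The three steps most likely to fail:

Step 1. Branched selectivity is only about 3:1, the enantiomeric excess of 2 fixes the diastereomeric purity of everything after step 8, and 2 must be distilled from heptanal without racemising. The fallback sets out from 1 and replaces hydroformylation by zirconium-catalysed asymmetric carboalumination: Me3Al with (−)-bis(1-neomenthylindenyl)zirconium dichloride in CH2Cl2 gives dimethyl[(2R)-2-methylhexyl]alumane F1, which is oxidised in the flask with O2 to (2R)-2-methylhexan-1-ol F2 (ca. 75% ee, the minor enantiomer removed by lipase-catalysed acetylation). Dess–Martin oxidation of F2 comes back to the route at 2.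

Step 6 (the proposed new method). The hindered tertiary hemiester may form or cyclise slowly, the enantioselectivity is unproven, and 12 can lose ee by retro-addition before it is iodinated. The fallback uses known chemistry and sets out from 10: a chiral phosphoric acid-catalysed acetalisation/oxa-Michael cascade with 4-methoxybenzaldehyde ((R)-TRIP, 4 Å MS, 1,2-dichloroethane, 40 °C) gives (2S,3aR,7aS)-2-(4-methoxyphenyl)-7a-vinyl-3a,7a-dihydro-1,3-benzodioxol-5(4H)-one F3, drawn as the exo-aryl diastereomer; its acetal centre is lost in the next operation. Acid-catalysed exchange of F3 with PhB(OH)2 (cat. camphorsulfonic acid, wet CH2Cl2) hands the diol to boron and comes back to the route at 12.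

Step 14. The Heck coupling has to work on a substrate with a free β-hydroxy ketone (base-induced dehydration to the quinol is the main danger) and an acidic enol in the partner. The fallback sets out from 15 and changes the bond-forming logic to metathesis then Suzuki coupling: cross-metathesis with vinylboronic acid pinacol ester (second-generation Grubbs catalyst RuCl2(=CHPh)(PCy3)(H2IMes), CH2Cl2, 40 °C) gives (2E,4E,6R)-N-{(3S,4R)-3,4-dihydroxy-6-oxo-3-[(E)-2-(4,4,5,5-tetramethyl-1,3,2-dioxaborolan-2-yl)ethenyl]cyclohex-1-en-1-yl}-2,4,6-trimethyldeca-2,4-dienamide F4. Suzuki–Miyaura coupling of F4 with 23 (Pd(PPh3)4, aq. K3PO4, THF, 23 °C) comes back to the route at 24.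

**Further compounds**
F1 | step 1 | dimethyl[(2R)-2-methylhexyl]alumane | CCCC[C@@H](C)C[Al](C)C
F2 | step 1 | (2R)-2-methylhexan-1-ol | CCCC[C@@H](C)CO
F3 | step 6 | (2S,3aR,7aS)-2-(4-methoxyphenyl)-7a-vinyl-3a,7a-dihydro-1,3-benzodioxol-5(4H)-one | C1=C[C@]2(C=C)O[C@@H](c3ccc(OC)cc3)O[C@@H]2CC1=O
F4 | step 14 | (2E,4E,6R)-N-{(3S,4R)-3,4-dihydroxy-6-oxo-3-[(E)-2-(4,4,5,5-tetramethyl-1,3,2-dioxaborolan-2-yl)ethenyl]cyclohex-1-en-1-yl}-2,4,6-trimethyldeca-2,4-dienamide | CCCC[C@@H](C)/C=C(C)/C=C(\C)C(=O)NC1=C[C@@](O)(/C=C/B2OC(C)(C)C(C)(C)O2)[C@H](O)CC1=O
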